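2 percentage points is the lead one set-up must hold over the next, or the answer is "none", so my question was what separation of the set-ups that lead requires.

| flask | starting material | second substrate | precatalyst | remark | time |
|---|---|---|---|---|---|
| dawn | 0.20 M | 0.20 M | 20 mM | run made earlier |  |
| summer | 0.20 M | 0.10 M | 20 mM | run made earlier |  |
| autumn | 0.20 M | 0.15 M | 20 mM | run made earlier |  |
| Monday's | 0.20 M (fed, over 6.40 min) | 0.200 M | 20 mM | all but starting material at the start; starting material goes in evenly over 6.40 min, the run ends at 8.0 min | 8.0 min |
| Thursday's | 0.20 M | 0.200 M (fed, over 6.40 min) | 20 mM | a stirred flask in which second substrate is dosed at a steady rate over 6.40 min without added volume, worked up at 8.0 min | 8.0 min |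
| Friday's | 0.20 M | 0.200 M | 20 mM | everything together in a closed stirred flask, run for 8.0 min | 8.0 min |
| Saturday's | 0.20 M | 0.200 M | 20 mM | a single well-mixed tank run continuously and read at steady state, 8.0 min in it on average |  |

- dawn (time / min: target / %, isomer of the product / %, starting material / %): 0.417: 1.1, 0, 99.7; 0.667: 1.2, 0, 95.9; 0.833: 4.5, 0.5, 95.7; 1.33: 7.6, 2.9, 90.0; 2.00: 13.0, 4.1, 84.7; 3.00: 21.3, 9.4, 73.1; 5.00: 32.0, 18.7, 49.0
- summer (time / min: target / %, isomer of the product / %, starting material / %): 0.500: 2.1, 0, 98.2; 1.33: 8.5, 0, 88.7; 2.50: 19.7, 8.0, 70.7; 4.00: 31.2, 18.7, 52.2; 6.00: 42.5, 28.2, 30.7; 8.00: 48.5, 33.4, 19.7; 10.0: 49.6, 38.7, 10.5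
- autumn (time / min: target / %, isomer of the product / %, starting material / %): 0.833: 4.6, 0, 95.3; 1.33: 7.9, 1.7, 88.2; 2.00: 14.1, 3.0, 82.8; 2.50: 18.1, 6.7, 74.4; 4.00: 27.6, 14.5, 55.1; 6.00: 38.4, 25.7, 34.7; 10.0: 51.9, 35.5, 14.0

(scatter of a reading: 1 percentage point)

- the stated concentrations are those of everything mixed, before any reaction; amounts are the same in each set-up
- the feed brings no volume worth counting
- the earlier runs were made in a closed, stirred flask

* the set-up with the highest share of target in all that became target or isomer of the product, at the outlet or at the end ("none" if the first two lie within 2 percentage points) (Monday's / Thursday's / Friday's / Saturday's / none)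
* share of target in all that became target or isomer of the product, at the outlet or at the end, Monday's
* share of target in all that became target or isomer of the product, at the outlet or at the end, Thursday's
* share of target in all that became target or isomer of the product, at the outlet or at the end, Friday's
* share of target in all that became target or isomer of the product, at the outlet or at the end, Saturday's

In the dawn run the first readings show target 1.1% and isomer of the product 0%, and the target share sinks as the runs age. I therefore treated product as born target and drifting towards a floor, like a lagging sensor: the share is the floor plus a small correction, which I took to follow the turnover rate, the rate of making product divided by the product present. Mid-run in summer and autumn that rate averaged 0.249 min⁻¹ with share 64.0%; later it averaged 0.0843 min⁻¹ with share 59.6%. The line through them has slope 0.272 min and intercept 57.3%. I call the slope the lag, the share gained above the floor per unit of turnover rate. A clear winner therefore needs a turnover rate 0.0737 min⁻¹ above the runner-up's.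

In Saturday's tank the turnover rate is one over the mean time, 0.125 min⁻¹, giving 60.7%. Autumn's late loss of starting material, read as pseudo-first-order, gave 0.227 min⁻¹. With it, I reckoned that Monday's feed leaves a fraction 36.7% unreacted, so its turnover rate is 0.131 min⁻¹ and its share 60.8%. Friday's, carried on from dawn's last reading, came out in my reckoning at 24.8% unreacted, which gives 59.3%. For Thursday's, with its slowly dosed second substrate, I borrowed summer's late rate, 0.0617 min⁻¹, giving 58.9%. In my reckoning Monday's stands 0.00600 min⁻¹ above Saturday's tank, less than the gap required, so my answer was none.

The forecast gave 53.5%, 58.5%, 59% and 55% for Monday's to Saturday's and named none, closing “Thursday and Friday tie, so none.”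

The simulation gave 61.6%, 58.8%, 59.4% and 60.6% in that order, and best: none.

    precatalyst → free catalyst (k = 0.00958 s⁻¹)
    catalyst intermediate A → free catalyst + target (k = 1.28 s⁻¹)
    target + free catalyst ⇌ isomer of the product + free catalyst, rate k3*[free catalyst]*[target] forward; the back reaction follows from the equilibrium constant (K = 0.750, k = 1.01 L mol⁻¹ s⁻¹)
    starting material + free catalyst ⇌ catalyst intermediate A (K = 1400 L mol⁻¹, k = 0.316 L mol⁻¹ s⁻¹)
    catalyst intermediate B → free catalyst + second product (k = 0.0205 s⁻¹)
    second substrate + free catalyst ⇌ catalyst intermediate B (K = 10.7 L mol⁻¹, k = 0.177 L mol⁻¹ s⁻¹)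

In these equations the drift of target and the loss of starting material both run on free catalyst, so I kept the lag multiplied by the loss rate as one figure in which the free catalyst cancels. At the end of Monday's, with 40.6% of the starting material left, floor plus that figure times unreacted over reacted fraction gives 61.5%. The neighbouring flask is Monday's with precatalyst cut to 0.0080 M. It ended with 70.8% of the starting material left, the same sum gives 72.3%, and the share of target in that flask stood at 70.8%.

The data are calculated with constants of no real substance; the scatter is artificial.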